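## Retrosynthetic overview

1. Target 20 ⇐ diester 18, where one saponification frees both CO2H and OH. 18 ⇐ N-oxide 17, whose N–O group is a traceless activator removed with B2pin2.
2. 17 ⇐ pyridine N-oxide 9 + 4-bromothiazole 16. A Pd-catalysed direct C–H arylation joins pyridine C6 to thiazole C4, and the pyridine carries neither halogen nor metal at that carbon.
3. Enabling feature: on the pyridine ring C2 (CO2Me), C4 and C5 (both OMe) are filled, so C6–H is the only C–H next to N(+)–O(−). It is acidified by that oxygen and by the C5 methoxy group, while C3–H is β and inert. On the thiazole ring, C2 (between S and N) couples first and leaves C4–Br for this step.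
4. 9 ⇐ kojic acid 1. The pyridine is the only ring made in the route (pyranone O→NH exchange, step 3), followed by Cl/OMe exchange and N-oxidation. The thiazole ring is bought as 2,4-dibromothiazole 14.
5. 16 ⇐ 14 + (S)-hept-6-en-2-yl acetate 13 by hydroboration and C2-selective B-alkyl Suzuki–Miyaura coupling. The single stereocentre comes from (S)-propylene oxide 10.

Key step: step 9

Remark on the chemistry: the carbinol centre of the target is read as (S) (O > CH2 chain > CH3 > H). It is bought in with (S)-propylene oxide, and no later step touches a bond at that carbon.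

## Route

**Step 1**
Reactants: 1 kojic acid
Product: 2 2-(hydroxymethyl)-5-methoxy-4H-pyran-4-one
Conditions: MeI (1.1 equiv), K2CO3, DMF, rt
Reagents that add atoms: iodomethane, CI
Why: Williamson-type O-methylation, in which carbonate deprotonates the enolic 5-OH of the pyranone ring (pKa about 8) but not the primary alcohol, so only the ring oxygen should be methylated.

**Step 2**
Reactants: 2 2-(hydroxymethyl)-5-methoxy-4H-pyran-4-one
Product: 4 5-methoxy-4-oxo-4H-pyran-2-carboxylic acid, via pyranone aldehyde 3 (not isolated)
Conditions: TEMPO (cat.), PhI(OAc)2 (2.2 equiv), MeCN/H2O, rt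
Reagents that add atoms: water, O
Why: TEMPO/PhI(OAc)2 oxoammonium oxidation takes the primary alcohol to aldehyde 3, whose hydrate is oxidised on to the acid in the aqueous medium, while the electron-poor pyranone ring offers nothing else to oxidise.

**Step 3**
Reactants: 4 5-methoxy-4-oxo-4H-pyran-2-carboxylic acid
Product: 5 5-methoxy-4-oxo-1,4-dihydropyridine-2-carboxylic acid
Conditions: 28 % aq. NH3, sealed vessel, 90 °C; then HCl to pH 3
Reagents that add atoms: ammonia, N
Why: Pyranone-to-pyridone exchange, in which ammonia adds in conjugate fashion at C6, the ring opens and recloses through nitrogen with loss of water (addition/ring-opening/ring-closure), a standard reaction of kojic and comenic acid ethers.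

**Step 4**
Reactants: 5 5-methoxy-4-oxo-1,4-dihydropyridine-2-carboxylic acid
Product: 8 methyl 4,5-dimethoxypyridine-2-carboxylate, via chloro acid chloride 6 (not isolated), via chloro ester 7 (not isolated)
Conditions: SOCl2, DMF (cat.), reflux; evaporate; MeOH, 0 °C; then NaOMe (excess), MeOH, reflux
Reagents that add atoms: thionyl chloride, O=S(Cl)Cl (chlorine stays only in 6 and 7); methanol, CO; sodium methoxide, [Na+].[O-]C
Why: Vilsmeier-type activation turns the acid into the acid chloride and the 4-pyridone into the 4-chloropyridine, methanolysis gives ester 7, and methoxide then replaces chloride by SNAr at C4 (para to the ring nitrogen and further activated by the ester), methoxide matching the methyl ester so that transesterification changes nothing.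

**Step 5**
Reactants: 8 methyl 4,5-dimethoxypyridine-2-carboxylate
Product: 9 methyl 4,5-dimethoxypyridine-2-carboxylate 1-oxide
Conditions: mCPBA (1.5 equiv), CH2Cl2, rt to reflux
Reagents that add atoms: mCPBA, OOC(=O)c1cccc(Cl)c1
Why: Peracid N-oxidation, for which the two methoxy groups keep the ring nitrogen nucleophilic despite the 2-ester, and which is placed before the sulfur-containing ring arrives so that no other oxidisable site is present.

**Step 6**
Reactants: 10 (S)-propylene oxide; 11 but-3-enylmagnesium bromide
Product: 12 (S)-hept-6-en-2-ol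
Conditions: CuI (10 mol %), THF, −30 °C to 0 °C; aq. NH4Cl
Reagents that add atoms: none
Why: Copper-catalysed Grignard opening of a terminal epoxide proceeds by SN2 attack at the unsubstituted CH2, so the C–O bond at the stereocentre is untouched and the (S) configuration of 10 is carried into 12.

**Step 7**
Reactants: 12 (S)-hept-6-en-2-ol
Product: 13 (S)-hept-6-en-2-yl acetate
Conditions: Ac2O, Et3N, DMAP (cat.), CH2Cl2, 0 °C to rt
Reagents that add atoms: acetic anhydride, CC(=O)OC(C)=O
Why: DMAP-catalysed O-acylation leaves the C–O bond and thus the (S) centre intact, and the acetate prevents Pd-mediated oxidation of the free carbinol in steps 8 and 9 and later falls in the same saponification as the methyl ester.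

**Step 8**
Reactants: 13 (S)-hept-6-en-2-yl acetate; 14 2,4-dibromothiazole
Product: 16 (2S)-7-(4-bromo-1,3-thiazol-2-yl)heptan-2-yl acetate, via B-alkyl-9-BBN borane 15 (not isolated)
Conditions: 9-BBN-H (1.1 equiv), THF, 0 °C to rt; then 14 (1.1 equiv), PdCl2(dppf)·CH2Cl2 (5 mol %), 3 M aq. K3PO4, DMF, 50 °C
Reagents that add atoms: 9-BBN-H, B1C2CCCC1CCC2 (boron unit stays only in 15)
Why: Anti-Markovnikov hydroboration of the terminal alkene is followed by B-alkyl Suzuki–Miyaura coupling, in which oxidative addition to 14 prefers the more electrophilic C2–Br between S and N so that C4–Br remains, and secondary acetates tolerate the phosphate base.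

**Step 9**
Reactants: 9 methyl 4,5-dimethoxypyridine-2-carboxylate 1-oxide; 16 (2S)-7-(4-bromo-1,3-thiazol-2-yl)heptan-2-yl acetate
Product: 17 methyl 6-{2-[(6S)-6-acetoxyheptyl]-1,3-thiazol-4-yl}-4,5-dimethoxypyridine-2-carboxylate 1-oxide
Conditions: Pd(OAc)2 (5 mol %), P(t-Bu)3·HBF4 (10 mol %), K2CO3 (2.5 equiv), toluene, 110 °C; 9 (2 equiv), slow addition of 16
Reagents that add atoms: none
Why: Pd(0)/P(t-Bu)3 inserts into the thiazole C4–Br bond of 16, a carbonate- or acetate-assisted concerted metalation–deprotonation cleaves the pyridine C6–H bond of 9, and reductive elimination forms the pyridine C6–thiazole C4 bond, the closest known reaction type being the Pd-catalysed direct C2–H arylation of pyridine N-oxides with aryl and N-heteroaryl bromides (for example 2-bromopyridines, which like 16 carry the bromide next to a ring nitrogen), a reaction in which ester-substituted N-oxides are among the better substrates. The step closes no ring and creates no stereocentre; the remote (S)-acetate centre is a spectator. Site selectivity on the pyridine ring is fixed by the substitution pattern: C2, C4 and C5 are occupied, C6–H is the only C–H adjacent to N(+)–O(−) and is further acidified by the ortho methoxy oxygen and the ester, whereas C3–H is β to nitrogen and lies outside the reach of the N-oxide effect. The chemoselectivity that is needed is C6–H of 9 over the thiazole C5–H of 16 and 17; it is favoured by the higher acidity of the N-oxide C–H, the apolar solvent, the excess of 9 and the slow addition of 16, which keeps the bromide scarce. K2CO3 in dry toluene leaves the methyl ester and the acetate intact. In this one operation the complete carbon skeleton with every substituent in place arises from two fragments of about half its size, and the pyridine needs neither halogen nor metal at the reacting carbon.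

**Step 10**
Reactants: 17 methyl 6-{2-[(6S)-6-acetoxyheptyl]-1,3-thiazol-4-yl}-4,5-dimethoxypyridine-2-carboxylate 1-oxide
Product: 18 methyl 6-{2-[(6S)-6-acetoxyheptyl]-1,3-thiazol-4-yl}-4,5-dimethoxypyridine-2-carboxylate
Conditions: B2pin2 (1.5 equiv), 1,4-dioxane, 100 °C
Reagents that add atoms: none
Why: Diboron-mediated deoxygenation of a pyridine N-oxide, in which the N-oxide oxygen attacks boron and is carried off as the B–O–B anhydride, is a mild oxygen transfer that leaves both esters, the thiazole sulfur and the stereocentre alone and avoids heterogeneous Pd, which the sulfur would poison.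

**Step 11**
Reactants: 18 methyl 6-{2-[(6S)-6-acetoxyheptyl]-1,3-thiazol-4-yl}-4,5-dimethoxypyridine-2-carboxylate
Product: 20 6-{2-[(6S)-6-hydroxyheptyl]-1,3-thiazol-4-yl}-4,5-dimethoxypyridine-2-carboxylic acid, via acetoxy acid 19 (not isolated)
Conditions: LiOH·H2O (5 equiv), THF/MeOH/H2O, rt to 40 °C; then 1 M HCl to pH 3–4
Reagents that add atoms: lithium hydroxide, [Li+].[OH-]
Why: Saponification cleaves the activated picolinate ester first and the secondary acetate next, both at the acyl–oxygen bond, so the carbinol C–O bond and its (S) configuration are retained and acidification to the isoelectric range releases 20.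

## Compound list

1 | kojic acid (5-hydroxy-2-(hydroxymethyl)-4H-pyran-4-one) | OCc1cc(=O)c(O)co1 | starting material
2 | 2-(hydroxymethyl)-5-methoxy-4H-pyran-4-one | OCc1cc(=O)c(OC)co1 | intermediate
3 | 5-methoxy-4-oxo-4H-pyran-2-carbaldehyde (not isolated) | O=Cc1cc(=O)c(OC)co1 | intermediate
4 | 5-methoxy-4-oxo-4H-pyran-2-carboxylic acid | OC(=O)c1cc(=O)c(OC)co1 | intermediate
5 | 5-methoxy-4-oxo-1,4-dihydropyridine-2-carboxylic acid | OC(=O)c1cc(=O)c(OC)c[nH]1 | intermediate
6 | 4-chloro-5-methoxypyridine-2-carbonyl chloride (not isolated) | ClC(=O)c1cc(Cl)c(OC)cn1 | intermediate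
7 | methyl 4-chloro-5-methoxypyridine-2-carboxylate (not isolated) | COC(=O)c1cc(Cl)c(OC)cn1 | intermediate
8 | methyl 4,5-dimethoxypyridine-2-carboxylate | COC(=O)c1cc(OC)c(OC)cn1 | intermediate
9 | methyl 4,5-dimethoxypyridine-2-carboxylate 1-oxide | COC(=O)c1cc(OC)c(OC)c[n+]1[O-] | intermediate
10 | (S)-propylene oxide | C[C@H]1CO1 | starting material
11 | but-3-enylmagnesium bromide (THF solution) | C=CCC[Mg]Br | starting material
12 | (S)-hept-6-en-2-ol | C=CCCC[C@H](C)O | intermediate
13 | (S)-hept-6-en-2-yl acetate | C=CCCC[C@H](C)OC(C)=O | intermediate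
14 | 2,4-dibromothiazole | Brc1csc(Br)n1 | starting material
15 | (2S)-7-(9-borabicyclo[3.3.1]nonan-9-yl)heptan-2-yl acetate (not isolated) | C(CCCC[C@H](C)OC(C)=O)B1C2CCCC1CCC2 | intermediate
16 | (2S)-7-(4-bromo-1,3-thiazol-2-yl)heptan-2-yl acetate | Brc1csc(CCCCC[C@H](C)OC(C)=O)n1 | intermediate
17 | methyl 6-{2-[(6S)-6-acetoxyheptyl]-1,3-thiazol-4-yl}-4,5-dimethoxypyridine-2-carboxylate 1-oxide | COC(=O)c1cc(OC)c(OC)c(-c2csc(CCCCC[C@H](C)OC(C)=O)n2)[n+]1[O-] | intermediate
18 | methyl 6-{2-[(6S)-6-acetoxyheptyl]-1,3-thiazol-4-yl}-4,5-dimethoxypyridine-2-carboxylate | COC(=O)c1cc(OC)c(OC)c(-c2csc(CCCCC[C@H](C)OC(C)=O)n2)n1 | intermediate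
19 | 6-{2-[(6S)-6-acetoxyheptyl]-1,3-thiazol-4-yl}-4,5-dimethoxypyridine-2-carboxylic acid (present as its lithium salt, not isolated) | OC(=O)c1cc(OC)c(OC)c(-c2csc(CCCCC[C@H](C)OC(C)=O)n2)n1 | intermediate
20 | 6-{2-[(6S)-6-hydroxyheptyl]-1,3-thiazol-4-yl}-4,5-dimethoxypyridine-2-carboxylic acid | COc1cc(C(=O)O)nc(-c2csc(CCCCC[C@H](C)O)n2)c1OC | target

## Step count and risks

Total step count: 11. Longest linear sequence: 8 steps (1–5, then 9–11). The thiazole branch (6–8) joins at step 9.

**Step 9 (C–H arylation).**
- What may go wrong:
  - Competing palladation at the thiazole C5–H would lead to self-arylation of the bromide and further arylation after coupling.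
  - The N,N-chelating biaryl could sequester palladium.
  - C–H cleavage at the site flanked by N–O and OMe could be slow, which would let hydrodebromination take over.
- Fallback: it sets out from 9 and 16 and comes back at 18, so step 10 falls away. N-oxide 9 would undergo deoxygenative bromination at its only free α-position (oxalyl bromide, Et3N, CH2Br2, 0 °C) to give methyl 6-bromo-4,5-dimethoxypyridine-2-carboxylate F1. Bromide 16 would be stannylated (Me3SnSnMe3, Pd(PPh3)4, toluene, 100 °C) to (2S)-7-[4-(trimethylstannyl)-1,3-thiazol-2-yl]heptan-2-yl acetate F2. Stille coupling of the two (Pd(PPh3)4, CuI, DMF, 80 °C) tolerates both esters and would give 18.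

**Step 8 (hydroboration/B-alkyl Suzuki–Miyaura coupling).**
- What may go wrong:
  - Site selectivity could erode through a second coupling at C4.
  - The alkyl transfer could be lost to β-hydride elimination or protodeboronation.
  - The aqueous base could partly hydrolyse the acetate.
- Fallback: it sets out from 13 (through borane 15) and comes back at 16. Borane 15 would be oxidised (NaBO3·4H2O, THF/H2O, rt) to (2S)-7-hydroxyheptan-2-yl acetate F3. Appel iodination (I2, PPh3, imidazole, CH2Cl2) would convert it into (2S)-7-iodoheptan-2-yl acetate F4. Zinc insertion (Zn dust, LiCl, THF, 40 °C) would then give [(6S)-6-acetoxyheptyl]zinc iodide F5. Base-free Negishi coupling with 14 (Pd(PPh3)4, THF, rt to 50 °C) is the reaction type with the closest precedent for C2-selective alkylation of 14, and it would give 16.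

**Step 4 (telescoped chlorination/methanolysis/SNAr).**
- What may go wrong:
  - Chlorodehydroxylation of the poorly soluble pyridone could be incomplete.
  - Adventitious hydroxide could saponify the ester during the hot methoxide stage.
  - The ortho methoxy donor could slow the displacement.
- Fallback: it sets out from 5 and comes back at 8, and replaces the chloride detour by direct O-alkylation. Fischer esterification (MeOH, H2SO4, reflux) would give methyl 5-methoxy-4-oxo-1,4-dihydropyridine-2-carboxylate F6. Its 4-hydroxypyridine tautomer would be O-methylated under Mitsunobu conditions (MeOH, PPh3, DIAD, THF, 0 °C to rt) to give 8.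

## Further compounds

F1 | step 9 | methyl 6-bromo-4,5-dimethoxypyridine-2-carboxylate | COC(=O)c1cc(OC)c(OC)c(Br)n1
F2 | step 9 | (2S)-7-[4-(trimethylstannyl)-1,3-thiazol-2-yl]heptan-2-yl acetate | C[Sn](C)(C)c1csc(CCCCC[C@H](C)OC(C)=O)n1
F3 | step 8 | (2S)-7-hydroxyheptan-2-yl acetate | OCCCCC[C@H](C)OC(C)=O
F4 | step 8 | (2S)-7-iodoheptan-2-yl acetate | ICCCCC[C@H](C)OC(C)=O
F5 | step 8 | [(6S)-6-acetoxyheptyl]zinc iodide | I[Zn]CCCCC[C@H](C)OC(C)=O
F6 | step 4 | methyl 5-methoxy-4-oxo-1,4-dihydropyridine-2-carboxylate | COC(=O)c1cc(=O)c(OC)c[nH]1
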